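**Retrosynthetic overview**
1. Target ⇐ Horner–Wadsworth–Emmons olefination at C13 of the 3β-acetoxy C18 methyl ketone with a silyl phosphonoacetate (sets 13E; the acid is freed on work-up).
2. 8(17)-Methylene ⇐ anti elimination of the equatorial 8α-hydroxyl; 3β-OAc ⇐ acetylation of the 3β-alcohol.
3. Key disconnection: the C3–O bond, made by site- and stereoselective hydroxylation of the equatorial C3–H of 8α-hydroxy-14,15-dinorlabdan-13-one (new ditopic manganese catalyst).
4. That hydroxy ketone ⇐ oxidative excision of C14 and C15 from (−)-sclareol.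
5. No ring is formed: rings A and B with C5, C9 and C10 come intact from sclareol; only C3 is set in the route.

Assumption: the SMILES is read as the normal-series labdane (3S,5R,9S,10R; 3β-OAc equatorial, 5α-H, 9α-H, 10β-CH3), the same absolute series as (−)-sclareol.

Catalyst used in step 2: Mn(OTf)2(cal-PDP), a divalent manganese triflate complex of a new ligand. cal-PDP is (S,S)-PDP [(2S,2'S)-1,1'-bis(pyridin-2-ylmethyl)-2,2'-bipyrrolidine] with a 5-triisopropylsilyl group on each pyridine. One pyridine also carries, through a flat rigid xanthene-4,5-diyl span, a 2-pyridone (cis-amide) hydrogen-bonding site.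

**Step 1**
Reactants: 1 (−)-sclareol [(13R)-labd-14-ene-8α,13-diol]
Product: 4 8α-hydroxy-14,15-dinorlabdan-13-one, via labdane-8α,13,14,15-tetraol 2 (not isolated), via 8α,13-dihydroxy-15-norlabdan-14-al 3 (not isolated)
Conditions: OsO4 (1 mol%), NaIO4 (3.5 equiv), THF/H2O 1:1, 45 °C
Reagents that add atoms: none
Why: Lemieux–Johnson dihydroxylation of the vinyl group followed by two periodate cleavages (C14–C15, then the α-hydroxy aldehyde C13–C14) removes C15 and C14 and leaves the C13 methyl ketone with its original oxygen; no ring stereocenter is touched.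

**Step 2**
Reactants: 4 8α-hydroxy-14,15-dinorlabdan-13-one
Product: 5 3β,8α-dihydroxy-14,15-dinorlabdan-13-one
Conditions: Mn(OTf)2(cal-PDP) (3 mol%), H2O2 (50% aq., 1.5 equiv, syringe pump), AcOH (2 equiv), MeCN, −35 °C
Reagents that add atoms: hydrogen peroxide, OO
Why: Proposed new method: the pyridone site of the catalyst is designed to clamp the 8α-OH/C13=O head of 4 (O–H···O=C and N–H···O=C13) while the rigid span lies against the flat α face, holding the Mn-oxo at the opposite pole of the trans-decalin; there the equatorial C3–H, which is antiparallel to the C8–O8 bond, points at the oxo for a near-linear hydrogen-atom transfer, whereas the intrinsically preferred equatorial C2–H diverges from that axis by about 70°; ring B and side-chain C–H bonds are deactivated by the hydroxyl and ketone as in sclareolide-type substrates; hydrogen abstraction and fast OH rebound proceed with retention, so the new oxygen is equatorial (3β, 3S), and the geminal axial C3–H of the product is turned away from the oxidant, which should slow ketone formation; the closest known reaction types are the undirected Mn(PDP)/H2O2 methylene hydroxylation of terpenoids (C2-favoured on this ring system) and remote C–H oxygenation steered by hydrogen-bond recognition between substrate and a lactam- or acid-bearing catalyst.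

**Step 3**
Reactants: 5 3β,8α-dihydroxy-14,15-dinorlabdan-13-one
Product: 6 3β-acetoxy-8α-hydroxy-14,15-dinorlabdan-13-one
Conditions: Ac2O (3 equiv), pyridine, 23 °C
Reagents that add atoms: acetic anhydride, CC(=O)OC(C)=O
Why: Standard O-acylation; only the secondary equatorial 3β-OH reacts, the hindered tertiary 8α-OH is inert under these conditions, and C3 keeps its configuration because the C–O bond is not broken.

**Step 4**
Reactants: 6 3β-acetoxy-8α-hydroxy-14,15-dinorlabdan-13-one
Product: 8 3β-acetoxy-14,15-dinorlabd-8(17)-en-13-one, via 8α-chlorosulfite 7 (not isolated)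
Conditions: SOCl2 (1.5 equiv), pyridine (6 equiv), CH2Cl2, −78 °C
Reagents that add atoms: none
Why: E2 elimination of the chlorosulfite of an equatorial tertiary alcohol; only the C17 methyl hydrogens can become anti-periplanar to the equatorial C8–O bond (the C7 and C9 hydrogens are gauche), so the exocyclic 8(17)-alkene is favoured, as established for 8α-hydroxy labdanes and drimanes at low temperature; C9 is not epimerised.

**Step 5**
Reactants: 8 3β-acetoxy-14,15-dinorlabd-8(17)-en-13-one, 9 trimethylsilyl (diethoxyphosphoryl)acetate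
Product: 12 3β-acetoxylabda-8(17),13E-dien-15-oic acid, via lithiated phosphonate 10 (not isolated), via trimethylsilyl ester 11 (not isolated)
Conditions: 9 (1.6 equiv), n-BuLi (1.5 equiv), THF, −78 °C; add 8, −78 to 40 °C; 1 M HCl work-up; E isomer purified on AgNO3-impregnated silica
Reagents that add atoms: none
Why: Horner–Wadsworth–Emmons olefination of the unhindered methyl ketone gives mainly the E enoate (ester trans to the larger C12 chain); the stabilised phosphonate anion does not attack the acetate, and the silyl ester hydrolyses on aqueous work-up, so the free acid is obtained without a saponification that would cleave the 3-acetate; no stereocenter is formed.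

**Compound list**
1 | (−)-sclareol, (13R)-labd-14-ene-8α,13-diol | C[C@@]1(O)CC[C@H]2C(C)(C)CCC[C@]2(C)[C@H]1CC[C@@](C)(O)C=C | starting material
2 | (13R)-labdane-8α,13,14,15-tetraol (C14 epimers) | C[C@@]1(O)CC[C@H]2C(C)(C)CCC[C@]2(C)[C@H]1CC[C@@](C)(O)C(O)CO | intermediate
3 | (13R)-8α,13-dihydroxy-15-norlabdan-14-al | C[C@@]1(O)CC[C@H]2C(C)(C)CCC[C@]2(C)[C@H]1CC[C@@](C)(O)C=O | intermediate
4 | 8α-hydroxy-14,15-dinorlabdan-13-one (5α-H, 9α-H, 10β-CH3) | C[C@@]1(O)CC[C@H]2C(C)(C)CCC[C@]2(C)[C@H]1CCC(C)=O | intermediate
5 | 3β,8α-dihydroxy-14,15-dinorlabdan-13-one | C[C@@]1(O)CC[C@H]2C(C)(C)[C@@H](O)CC[C@]2(C)[C@H]1CCC(C)=O | intermediate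
6 | 3β-acetoxy-8α-hydroxy-14,15-dinorlabdan-13-one | C[C@@]1(O)CC[C@H]2C(C)(C)[C@@H](OC(C)=O)CC[C@]2(C)[C@H]1CCC(C)=O | intermediate
7 | 8α-chlorosulfite of 6 (sulfur configuration undefined) | C[C@@]1(OS(Cl)=O)CC[C@H]2C(C)(C)[C@@H](OC(C)=O)CC[C@]2(C)[C@H]1CCC(C)=O | intermediate
8 | 3β-acetoxy-14,15-dinorlabd-8(17)-en-13-one | C=C1CC[C@H]2C(C)(C)[C@@H](OC(C)=O)CC[C@]2(C)[C@H]1CCC(C)=O | intermediate
9 | trimethylsilyl (diethoxyphosphoryl)acetate | CCOP(=O)(OCC)CC(=O)O[Si](C)(C)C | starting material
10 | lithium salt of 9 (lithiated at the P–CH2–C carbon) | [Li+].CCOP(=O)(OCC)[CH-]C(=O)O[Si](C)(C)C | intermediate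
11 | trimethylsilyl 3β-acetoxylabda-8(17),13E-dien-15-oate | C=C1CC[C@H]2C(C)(C)[C@@H](OC(C)=O)CC[C@]2(C)[C@H]1CC/C(C)=C/C(=O)O[Si](C)(C)C | intermediate
12 | 3β-acetoxylabda-8(17),13E-dien-15-oic acid (3S,5R,9S,10R) | C=C1CC[C@H]2C(C)(C)[C@@H](OC(C)=O)CC[C@]2(C)[C@H]1CC/C(C)=C/C(=O)O | target

**Step count and risks**
Total steps: 5. Longest linear sequence: 5 (from sclareol).

Steps most likely to fail:

- **Step 2 (new hydroxylation).** The risk is C2 instead of C3 attack, over-oxidation to the 3-ketone, and weak substrate binding. The fallback uses known chemistry and sets out from 1. Whole-cell hydroxylation of sclareol with a fungus (strain picked from a panel to give the 3β-alcohol as main product), a reported biotransformation, yields 3β-hydroxysclareol F1. Cleavage of F1 under the step 1 conditions (OsO4 cat., NaIO4, THF/H2O) then gives 5, where the route is rejoined.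

- **Step 4 (dehydration).** The risk is endocyclic 7-ene and 8-ene isomers and capture of a C8 cation by the C13 ketone to give a cyclic enol ether. The fallback sets out from 6 and removes the ketone first. Olefination of 6 with allyl (diethoxyphosphoryl)acetate (NaH, THF) gives allyl (13E)-3β-acetoxy-8α-hydroxylabd-13-en-15-oate F2. Syn elimination with the Burgess reagent (benzene, 50 °C) through the methyl hydrogens gives allyl 3β-acetoxylabda-8(17),13E-dien-15-oate F3. Deallylation with Pd(PPh3)4 and morpholine in THF returns to the route at 12.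

- **Step 5 (olefination to the free acid).** The risk is modest E/Z selectivity and a difficult separation of the isomeric acids. The fallback sets out from 8. Olefination with trimethyl phosphonoacetate (NaH, THF) gives methyl 3β-acetoxylabda-8(17),13E-dien-15-oate F4, whose E and Z esters separate readily on AgNO3-silica. KOH in MeOH/H2O cleaves both esters to 3β-hydroxylabda-8(17),13E-dien-15-oic acid F5. Ac2O in pyridine followed by aqueous hydrolysis of the mixed anhydride returns to the route at 12.

**Further compounds**
F1 | step 2 | 3β-hydroxysclareol, (13R)-labd-14-ene-3β,8α,13-triol | C[C@@]1(O)CC[C@H]2C(C)(C)[C@@H](O)CC[C@]2(C)[C@H]1CC[C@@](C)(O)C=C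
F2 | step 4 | allyl (13E)-3β-acetoxy-8α-hydroxylabd-13-en-15-oate | C[C@@]1(O)CC[C@H]2C(C)(C)[C@@H](OC(C)=O)CC[C@]2(C)[C@H]1CC/C(C)=C/C(=O)OCC=C
F3 | step 4 | allyl 3β-acetoxylabda-8(17),13E-dien-15-oate | C=C1CC[C@H]2C(C)(C)[C@@H](OC(C)=O)CC[C@]2(C)[C@H]1CC/C(C)=C/C(=O)OCC=C
F4 | step 5 | methyl 3β-acetoxylabda-8(17),13E-dien-15-oate | C=C1CC[C@H]2C(C)(C)[C@@H](OC(C)=O)CC[C@]2(C)[C@H]1CC/C(C)=C/C(=O)OC
F5 | step 5 | 3β-hydroxylabda-8(17),13E-dien-15-oic acid | C=C1CC[C@H]2C(C)(C)[C@@H](O)CC[C@]2(C)[C@H]1CC/C(C)=C/C(=O)O
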